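Atom numbers C1–C8a are those of the dihydronaphthalene core of the target and are kept for every intermediate. Ring A is the fused benzene ring, ring B the partly saturated ring, and ring C the aryl group on C1.

## Analysis of the target

The target (16) is a 1-aryl-1,2-dihydronaphthalene. Ring A carries OMe on C6 and OH on C7, ring B is C1–C2–C3=C4–C4a–C8a, and ring C is a 4-hydroxy-3-methoxyphenyl group on C1. C3 bears a formyl group, and the C3=C4 bond is conjugated with both the aldehyde and ring A; C2 bears a hydroxymethyl group. The two stereocentres are adjacent: C1 is S and doubly benzylic, C2 is R and γ to the enal carbonyl, and the aryl and hydroxymethyl groups are trans on ring B. The sensitive features are the enal, two free guaiacol-type phenols, the C2–H (a vinylogous α-position) and the tendency of ring B to aromatise with loss of both stereocentres. The synthesis is hard for three reasons: the C1/C2 pair must be set in absolute terms next to sp2 carbons, ring A must be substituted without regiochemical ambiguity, and two one-carbon substituents (CH2OH on C2, CHO on C3) must be held at different oxidation levels. The strategy rests on C1, which carries only ring C, one hydrogen and two ring bonds, to C2 and to C8a, and on the fact that C8a lies para to the C6 methoxy group. C1 can therefore be the carbonyl carbon of an O-protected vanillin, joined to C2 by allyl transfer and to C8a by capture of the derived benzylic cation, so that both aromatic rings come from vanillin (1).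

## Retrosynthetic reasoning

**16 ⇒ 15.** The last operation is deprotection. The three hydroxyl groups of 16 are carried as benzyl ethers in 15. Benzyl ethers survive organomagnesium and organolithium reagents, Lewis acids at low temperature, peroxide and aluminium amide. A para-benzyloxy group is also the donor that makes the C1 cation accessible, whereas a silyl ether there could lose silicon once the cation has formed. The forward step must cleave three O–CH2Ph bonds without touching the enal or the C3=C4 bond, so hydrogenolysis is excluded and a Lewis-acid debenzylation with a cation scavenger is needed.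

**15 ⇒ 14 ⇒ 13 ⇒ 12.** The enal is traced back to an exocyclic methylene on C3. The aldehyde of 15 comes from allylic alcohol 14 by allylic oxidation, 14 from spiro-epoxide 13 by base-induced isomerisation, and 13 from alkene 12 by epoxidation. This sequence is chosen because the ring-forming step leaves exactly this methylene, which already contains the future formyl carbon. What is missing is oxygen on that carbon and a shift of the double bond into the ring toward C4. The isomerisation must remove a hydrogen from benzylic C4 and not the single hydrogen on C2.

**12 ⇒ 10 + 2 (via 11).** This is the central disconnection: both bonds to C1 that are not to ring C are cut, C1–C2 and C1–C8a. They converge on one carbon that has no other substituent, so C1 becomes the aldehyde carbon of 2, C2 the γ-carbon of allylboronate 10, and C8a a nucleophilic arene carbon para to OMe. The gain is a convergent union of two vanillin-derived halves that forms ring B and both stereocentres. In the forward direction a chiral Brønsted acid must control the allyl transfer to give borate 11, and a Lewis acid must then ionise the benzylic oxygen so that ring A closes onto C1.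

**10 ⇒ 8 (via 9).** The bond between the boron-bearing CH2 and the alkene carbon is cut, which amounts to a one-carbon insertion into the C–B bond of alkenylboronate 8. The alkene geometry of 10 is translated by the chair transition state into the configuration at C2, so its geometric purity limits the enantiomeric purity of everything downstream. A substitution route through a π-allyl metal intermediate could interconvert the two geometries, which differ only in which CH2 group faces the CH2OBn group. A 1,2-metallate shift moves the intact alkenyl group and cannot do that.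

**8 ⇒ 7.** The C–B and C–H bonds on the alkene are cut, leading to alkyne 7. Syn addition of boron and hydrogen fixes the geometry by mechanism. The propargylic oxygen should direct boron to the distal carbon, and a regiochemical error would give a constitutional isomer that can be separated, not the enantiomer of the product.

**7 ⇒ 4 + 5 (via 6).** The sp–sp3 bond between the benzylic carbon and the alkyne is cut, giving benzylic bromide 4 and terminal alkyne 5, joined through acetylide 6. This brings in ring A with C4 and the C2–CH2O unit in one step.

**4 ⇒ 3 ⇒ 2 ⇒ 1.** Functional-group changes lead back to vanillin (1). Aldehyde 2 is used twice: as the electrophile of the key step (ring C and C1) and, after reduction and bromination, as the source of ring A and C4.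

## Alternatives that were turned down

**Alternative 1:** The disconnection passes through a temporary cyclopropane. Ring B is opened at C1–C8a and a bond C1–C3 is added, which leads to the bicyclic keto lactone A2 and, one step earlier, to the (E)-cinnamyl α-diazo-β-keto ester A1.
- Forward key step: A1 loses nitrogen on a chiral dirhodium tetracarboxylate or carboxamidate Rh2L4 (divalent rhodium), and the carbene adds to the E-alkene. This forms C2–C3 and C1–C3 and closes cyclopropane and lactone together. A Lewis acid would later open A2 at C1–C3 to a benzylic cation that the aroyl ring captures at C8a (homo-Nazarov closure).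
- For: the carbon on C3 arrives at the carboxyl level and the carbon on C2 at the alcohol level, so the two substituents are differentiated from the start. The later cation has no alkene nearby. On both points it is stronger than the chosen route.
- Against: the carbene carries two acceptor groups, the class for which enantiocontrol in intramolecular cyclopropanation of 1,2-disubstituted alkenes is least dependable. The arene that must attack the cation is an aryl ketone, deactivated at the carbon ortho to C=O that has to react. The silyl-protected para oxygen can be lost from the cation. After ring closure, C4 must still go from ketone to alkene and the lactone to the hydroxy enal, so the step count is not lower.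
- Comparison: the chosen strategy gives up the built-in oxidation pattern. In return it closes onto an electron-rich, unacylated ring A, sets C2 in a closed chair transition state and needs no diazo compound.

**Alternative 2:** Ring A itself is disconnected, at C4a–C8a and C7–C8, into an alkyne on C1 and a 2-pyranone on C4. The substrate is the 3-bromo-4-methoxy-2-pyranone A3, with an alkene tether that holds pyranone and C2 cis and a terminal alkyne on stereogenic C1.
- Forward key step: on heating, the pyranone diene of A3 adds to the alkyne and the adduct expels carbon dioxide, which forms the benzene ring and closes ring B at once to give the 7-bromo-1,2-dihydronaphthalene A4.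
- For: the substitution pattern of ring A is fixed by the pyranone and cannot come out as a regioisomer, the C3=C4 bond and both oxygenated carbons are in place, and the conditions are neutral. On ring A regiochemistry it is stronger than any electrophilic closure.
- Against: the key step creates no stereocentre. The C1/C2 pair must be built beforehand in an acyclic, benzylic and propargylic setting and then survive prolonged heating, where propargyl–allene isomerisation would racemise C1. The functionalised bromopyranone with its defined trisubstituted alkene is a long linear sequence. The bromine on C7 of A4 must later be exchanged for oxygen on a hindered, electron-rich ring.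
- Comparison: building a guaiacyl ring from scratch is poor step economy when both rings are vanillin units. The chosen strategy takes ring A ready-made, and its regiochemical risk is small because closure para to OMe is preferred both electronically and sterically.

**Alternative 3:** The one-carbon unit C4 is disconnected (C3–C4 and C4–C4a), leading to the 1,1-diaryl dimethyl acetal A5, in which ring A is already bonded to C1.
- Forward key step: under Vilsmeier conditions (POCl3/DMF) the acetal gives an enol ether that is formylated at C3. C4a of ring A then attacks one end of the vinylogous iminium ion and closes ring B with the enal in place, giving the protected enal A6, which carries the ring A oxygen as an allyl ether and the other two oxygens as acetates.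
- For: the enal and the C3=C4 bond appear in the ring-forming step at the final oxidation level, so only deprotection of A6 follows. This endgame is clearly shorter than the three steps the chosen route spends on the exocyclic methylene.
- Against: C1 of A5 is flanked by two aryl groups that differ only in the position and protection of their oxygens (4-acetoxy-3-methoxyphenyl and 3-allyloxy-4-methoxyphenyl). Building that centre next to C2 with absolute and relative control is the hard part of the problem, moved into the precursor. The cyclisation must also choose ring A over ring C on the strength of an allyl ether against an acetate, and the iminium intermediate can tautomerise through C2.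
- Comparison: the chosen strategy creates C1 last, diastereoselectively from C2, and never has to distinguish two nearly identical aryl groups on one carbon.

Key step: step 7

**Assumption:** the sense of induction known for this class of binaphthyl phosphoric acid with aryl aldehydes (the (R)-acid directs the allyl group to the Re face) is taken to hold for boronate 10, so the (S)-acid is specified. If the sense were opposite, the (R)-acid would be used and nothing else would change.

**Remark:** 13 is written without configuration at its spiro carbon, because both epimers lead to 14.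

## Route

Step 1
Reactants: 1 vanillin (4-hydroxy-3-methoxybenzaldehyde)
Product: 2 4-(benzyloxy)-3-methoxybenzaldehyde
Conditions: BnBr, K2CO3, DMF, rt
Reagents that add atoms: benzyl bromide, BrCc1ccccc1
Why: Williamson ether synthesis; the phenoxide of 1 is alkylated on oxygen and the aldehyde is inert to carbonate base.

Step 2
Reactants: 2 4-(benzyloxy)-3-methoxybenzaldehyde
Product: 3 [4-(benzyloxy)-3-methoxyphenyl]methanol
Conditions: NaBH4, MeOH, 0 °C
Reagents that add atoms: none
Why: Borohydride reduction of an aryl aldehyde to the benzylic alcohol; part of 2 is kept back for step 7.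

Step 3
Reactants: 3 [4-(benzyloxy)-3-methoxyphenyl]methanol
Product: 4 1-(benzyloxy)-4-(bromomethyl)-2-methoxybenzene
Conditions: PBr3, Et2O, 0 °C
Reagents that add atoms: phosphorus tribromide, BrP(Br)Br
Why: Conversion of a primary benzylic alcohol into the bromide through its phosphite ester and SN2 displacement; the electron-rich bromide is used without storage.

Step 4
Reactants: 4 1-(benzyloxy)-4-(bromomethyl)-2-methoxybenzene; 5 benzyl prop-2-yn-1-yl ether
Product: 7 1-(benzyloxy)-4-[4-(benzyloxy)but-2-yn-1-yl]-2-methoxybenzene, via alkynylmagnesium bromide 6 (not isolated)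
Conditions: 5, EtMgBr, THF, 0 °C → rt; then CuBr·SMe2 (10 mol%), 4, THF, rt → 50 °C
Reagents that add atoms: none
Why: Deprotonation of the terminal alkyne gives Grignard reagent 6, and its copper-catalysed substitution of the benzylic bromide forms the sp–sp3 bond (copper-catalysed alkylation of an alkynyl Grignard reagent); the base is consumed in the coupling, so the skipped aryl alkyne is not left in contact with a base that could isomerise it to an allene.

Step 5
Reactants: 7 1-(benzyloxy)-4-[4-(benzyloxy)but-2-yn-1-yl]-2-methoxybenzene
Product: 8 2-[(2Z)-4-(benzyloxy)-1-[4-(benzyloxy)-3-methoxyphenyl]but-2-en-2-yl]-4,4,5,5-tetramethyl-1,3,2-dioxaborolane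
Conditions: CuCl (5 mol%), PCy3 (6 mol%), NaOt-Bu (15 mol%), B2pin2, MeOH (2 equiv), PhMe, rt
Reagents that add atoms: bis(pinacolato)diboron, CC1(C)OB(OC1(C)C)B1OC(C)(C)C(C)(C)O1
Why: Copper-catalysed formal hydroboration (protoboration) of an internal propargylic ether: the monovalent copper boryl adds syn across the triple bond with copper on the carbon next to CH2OBn (the C–Cu bond is stabilised by the adjacent C–O dipole) and boron on the distal carbon, and methanol protonates the alkenylcopper with retention; syn addition fixes the Z geometry, with CH2Ar and CH2OBn cis and boron trans to CH2OBn.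

Step 6
Reactants: 8 2-[(2Z)-4-(benzyloxy)-1-[4-(benzyloxy)-3-methoxyphenyl]but-2-en-2-yl]-4,4,5,5-tetramethyl-1,3,2-dioxaborolane
Product: 10 2-[(2Z)-4-(benzyloxy)-2-{[4-(benzyloxy)-3-methoxyphenyl]methyl}but-2-en-1-yl]-4,4,5,5-tetramethyl-1,3,2-dioxaborolane, via lithium chloromethyl boronate complex 9 (not isolated)
Conditions: BrCH2Cl, n-BuLi, THF, −78 °C → rt
Reagents that add atoms: bromochloromethane, ClCBr
Why: Matteson homologation: chloromethyllithium generated in the presence of 8 adds to boron to give ate complex 9, and on warming the alkenyl group migrates from boron to carbon with loss of chloride; the migrating sp2 carbon keeps its substituents in place, so the geometry of 8 is carried unchanged into 10.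

Step 7
Reactants: 10 2-[(2Z)-4-(benzyloxy)-2-{[4-(benzyloxy)-3-methoxyphenyl]methyl}but-2-en-1-yl]-4,4,5,5-tetramethyl-1,3,2-dioxaborolane; 2 4-(benzyloxy)-3-methoxybenzaldehyde
Product: 12 (1S,2R)-7-(benzyloxy)-1-[4-(benzyloxy)-3-methoxyphenyl]-2-[(benzyloxy)methyl]-6-methoxy-3-methylidene-1,2,3,4-tetrahydronaphthalene, via homoallylic pinacol borate 11 (not isolated)
Conditions: (S)-3,3′-bis(2,4,6-triisopropylphenyl)-1,1′-binaphthyl-2,2′-diyl hydrogen phosphate (C50H57O4P, 5 mol%), 4 Å molecular sieves, PhMe, −30 → 0 °C; then CH2Cl2, BF3·OEt2 (0.3 equiv), −78 → −30 °C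
Reagents that add atoms: none
Why: The phosphoric acid binds the boronate through P–OH (to a pinacol oxygen) and the aldehyde through P=O (to the formyl hydrogen), and the allyl group is transferred through a closed six-membered chair transition state of the Zimmerman–Traxler type, forming C1–C2 at the γ-carbon of 10 and moving the double bond to the exocyclic position on C3; this is the known phosphoric-acid-catalysed allylboration of aryl aldehydes with γ-substituted allyl pinacol boronates. Because CH2OBn is trans to the CH2B group in 10 it sits equatorial in the chair and adduct 11 is the anti isomer, and the (S)-acid is expected to expose the Si face of 2, which makes C2 R and the carbinol carbon S. BF3·OEt2 then ionises the benzylic C1–O bond of 11, and the cation at C1 is stabilised as a quinoid oxocarbenium ion by the para benzyloxy group; the closest known reaction type is the acid-mediated Friedel–Crafts closure of p-alkoxybenzylic alcohols and their esters to 1-aryltetralins. Ring A, held in reach by C4 and C3, attacks the cation with C8a and loses a proton, closing ring B by a six-membered Friedel–Crafts alkylation (6-endo with respect to the arene, whose C4a–C8a bond becomes part of the new ring). Ionisation erases the carbinol configuration and C1 is set anew under control of C2: in the half-chair transition state ring C and the CH2OBn group avoid each other, so the aryl group ends trans to the C2 substituent and the product is (1S,2R). The step needs regioselectivity on ring A, which the substrate secures because the ortho position para to OMe is both the more activated and the unhindered one, whereas the other ortho position lies between the benzylic carbon and OMe. It also needs the arene to trap the cation faster than the cation loses the C2 proton or engages the 1,1-disubstituted alkene; the six-membered closure onto a dialkoxyarene, the low temperature and the substoichiometric Lewis acid serve that purpose, and the homoallylic alkene could reach C1 only through a four-membered ring.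

Step 8
Reactants: 12 (1S,2R)-7-(benzyloxy)-1-[4-(benzyloxy)-3-methoxyphenyl]-2-[(benzyloxy)methyl]-6-methoxy-3-methylidene-1,2,3,4-tetrahydronaphthalene
Product: 13 (3S,4S)-6-(benzyloxy)-4-[4-(benzyloxy)-3-methoxyphenyl]-3-[(benzyloxy)methyl]-7-methoxy-3,4-dihydro-1H-spiro[naphthalene-2,2′-oxirane] (both epimers at the spiro carbon C3; the S descriptor at C2 is a formal change of priorities, not of geometry)
Conditions: dimethyldioxirane, acetone/CH2Cl2, 0 °C
Reagents that add atoms: dimethyldioxirane, CC1(C)OO1
Why: Electrophilic epoxidation of the exocyclic 1,1-disubstituted alkene, the only C=C bond in 12; the neutral oxidant leaves no acid that could open the 2,2-disubstituted epoxide, and the configuration of the spiro carbon does not matter because that carbon becomes sp2 in step 9.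

Step 9
Reactants: 13 (3S,4S)-6-(benzyloxy)-4-[4-(benzyloxy)-3-methoxyphenyl]-3-[(benzyloxy)methyl]-7-methoxy-3,4-dihydro-1H-spiro[naphthalene-2,2′-oxirane]
Product: 14 {(3R,4S)-6-(benzyloxy)-4-[4-(benzyloxy)-3-methoxyphenyl]-3-[(benzyloxy)methyl]-7-methoxy-3,4-dihydronaphthalen-2-yl}methanol
Conditions: lithium 2,2,6,6-tetramethylpiperidide (LiNC9H18), Et2AlCl, PhMe, 0 °C; then 13, 0 °C → rt; aq. KNaC4H4O6
Reagents that add atoms: none
Why: Isomerisation of an epoxide to an allylic alcohol with a dialkylaluminium amide: aluminium binds the epoxide oxygen and the hindered amide removes a β-hydrogen syn to it through a cyclic transition state; the two benzylic hydrogens on C4 are more accessible and more acidic than the single tertiary hydrogen on C2, so the double bond should form between C3 and C4 and C2 keeps its configuration.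

Step 10
Reactants: 14 {(3R,4S)-6-(benzyloxy)-4-[4-(benzyloxy)-3-methoxyphenyl]-3-[(benzyloxy)methyl]-7-methoxy-3,4-dihydronaphthalen-2-yl}methanol
Product: 15 (3R,4S)-6-(benzyloxy)-4-[4-(benzyloxy)-3-methoxyphenyl]-3-[(benzyloxy)methyl]-7-methoxy-3,4-dihydronaphthalene-2-carbaldehyde
Conditions: MnO2, CH2Cl2, rt
Reagents that add atoms: none
Why: Chemoselective oxidation of a primary allylic alcohol to the enal with activated manganese dioxide; benzyl ethers and both stereocentres are untouched, and the reaction is stopped at full conversion to avoid dehydrogenation of ring B.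

Step 11
Reactants: 15 (3R,4S)-6-(benzyloxy)-4-[4-(benzyloxy)-3-methoxyphenyl]-3-[(benzyloxy)methyl]-7-methoxy-3,4-dihydronaphthalene-2-carbaldehyde
Product: 16 (3R,4S)-6-hydroxy-4-(4-hydroxy-3-methoxyphenyl)-3-(hydroxymethyl)-7-methoxy-3,4-dihydronaphthalene-2-carbaldehyde, the target (1S,2R in the atom numbering used in the text)
Conditions: BCl3, C6HMe5, CH2Cl2, −78 → −40 °C; then MeOH, H2O
Reagents that add atoms: none
Why: Lewis-acid cleavage of benzyl ethers: boron trichloride coordinates each ether oxygen and the benzyl cation is passed to pentamethylbenzene, a non-basic scavenger, so both phenols and the primary alcohol are released without hydrogenation; at low temperature the aryl methyl ethers, the enal and the C3=C4 bond should persist.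

## Compound list

1 | vanillin (4-hydroxy-3-methoxybenzaldehyde) | COc1cc(C=O)ccc1O | starting material
2 | 4-(benzyloxy)-3-methoxybenzaldehyde | COc1cc(C=O)ccc1OCc1ccccc1 | intermediate
3 | [4-(benzyloxy)-3-methoxyphenyl]methanol | COc1cc(CO)ccc1OCc1ccccc1 | intermediate
4 | 1-(benzyloxy)-4-(bromomethyl)-2-methoxybenzene | COc1cc(CBr)ccc1OCc1ccccc1 | intermediate
5 | benzyl prop-2-yn-1-yl ether | C#CCOCc1ccccc1 | starting material
6 | [3-(benzyloxy)prop-1-yn-1-yl]magnesium bromide | Br[Mg]C#CCOCc1ccccc1 | intermediate
7 | 1-(benzyloxy)-4-[4-(benzyloxy)but-2-yn-1-yl]-2-methoxybenzene | COc1cc(CC#CCOCc2ccccc2)ccc1OCc1ccccc1 | intermediate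
8 | 2-[(2Z)-4-(benzyloxy)-1-[4-(benzyloxy)-3-methoxyphenyl]but-2-en-2-yl]-4,4,5,5-tetramethyl-1,3,2-dioxaborolane | COc1cc(C/C(B2OC(C)(C)C(C)(C)O2)=C\COCc2ccccc2)ccc1OCc1ccccc1 | intermediate
9 | lithium 2-[(2Z)-4-(benzyloxy)-1-[4-(benzyloxy)-3-methoxyphenyl]but-2-en-2-yl]-2-(chloromethyl)-4,4,5,5-tetramethyl-1,3,2-dioxaborolan-2-uide | COc1cc(C/C([B-]2(CCl)OC(C)(C)C(C)(C)O2)=C\COCc2ccccc2)ccc1OCc1ccccc1.[Li+] | intermediate
10 | 2-[(2Z)-4-(benzyloxy)-2-{[4-(benzyloxy)-3-methoxyphenyl]methyl}but-2-en-1-yl]-4,4,5,5-tetramethyl-1,3,2-dioxaborolane | COc1cc(C/C(CB2OC(C)(C)C(C)(C)O2)=C\COCc2ccccc2)ccc1OCc1ccccc1 | intermediate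
11 | 2-{[(1S,2R)-1-[4-(benzyloxy)-3-methoxyphenyl]-2-[(benzyloxy)methyl]-3-{[4-(benzyloxy)-3-methoxyphenyl]methyl}but-3-en-1-yl]oxy}-4,4,5,5-tetramethyl-1,3,2-dioxaborolane | COc1cc([C@@H](OB2OC(C)(C)C(C)(C)O2)[C@@H](COCc2ccccc2)C(=C)Cc2ccc(OCc3ccccc3)c(OC)c2)ccc1OCc1ccccc1 | intermediate
12 | (1S,2R)-7-(benzyloxy)-1-[4-(benzyloxy)-3-methoxyphenyl]-2-[(benzyloxy)methyl]-6-methoxy-3-methylidene-1,2,3,4-tetrahydronaphthalene | COc1cc([C@H]2c3cc(OCc4ccccc4)c(OC)cc3CC(=C)[C@@H]2COCc2ccccc2)ccc1OCc1ccccc1 | intermediate
13 | (3S,4S)-6-(benzyloxy)-4-[4-(benzyloxy)-3-methoxyphenyl]-3-[(benzyloxy)methyl]-7-methoxy-3,4-dihydro-1H-spiro[naphthalene-2,2′-oxirane], both epimers at the spiro carbon | COc1cc([C@H]2c3cc(OCc4ccccc4)c(OC)cc3CC3(CO3)[C@@H]2COCc2ccccc2)ccc1OCc1ccccc1 | intermediate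
14 | {(3R,4S)-6-(benzyloxy)-4-[4-(benzyloxy)-3-methoxyphenyl]-3-[(benzyloxy)methyl]-7-methoxy-3,4-dihydronaphthalen-2-yl}methanol | COc1cc([C@H]2c3cc(OCc4ccccc4)c(OC)cc3C=C(CO)[C@@H]2COCc2ccccc2)ccc1OCc1ccccc1 | intermediate
15 | (3R,4S)-6-(benzyloxy)-4-[4-(benzyloxy)-3-methoxyphenyl]-3-[(benzyloxy)methyl]-7-methoxy-3,4-dihydronaphthalene-2-carbaldehyde | COc1cc([C@H]2c3cc(OCc4ccccc4)c(OC)cc3C=C(C=O)[C@@H]2COCc2ccccc2)ccc1OCc1ccccc1 | intermediate
16 | (3R,4S)-6-hydroxy-4-(4-hydroxy-3-methoxyphenyl)-3-(hydroxymethyl)-7-methoxy-3,4-dihydronaphthalene-2-carbaldehyde | COc1cc([C@H]2c3cc(O)c(OC)cc3C=C(C=O)[C@@H]2CO)ccc1O | target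

## Step count and risks

Total: 11 steps. Longest linear sequence: 11 steps (1 → 2 → 3 → 4 → 7 → 8 → 10 → 12 → 13 → 14 → 15 → 16); aldehyde 2 enters a second time in step 7.

**Step 7 (key step).** Three things may go wrong. The allyl transfer may be slow or poorly face-selective, because the boronate is substituted at both the β- and the γ-carbon and the aldehyde is electron-rich. In the cationic stage, the cation may lose the C2 proton or take a hydride from C2, either of which erases the only catalyst-set stereocentre. Acid may also move the exocyclic double bond.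

Fallback, setting out from 10 and 2 and returning at 12: the two events are separated. The allylboration is run under the same acid and worked up with water to the free alcohol (1S,2R)-1-[4-(benzyloxy)-3-methoxyphenyl]-2-[(benzyloxy)methyl]-3-{[4-(benzyloxy)-3-methoxyphenyl]methyl}but-3-en-1-ol F1, which can be purified and its enantiomeric purity checked. F1 is then cyclised in 1,1,1,3,3,3-hexafluoropropan-2-ol, a solvent that ionises p-alkoxybenzylic alcohols by hydrogen bonding without a Lewis acid, so ring closure becomes a dehydrative Friedel–Crafts alkylation under conditions that should leave the alkene alone.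

**Step 5.** Boron may be delivered to the wrong alkyne carbon, since the regiochemistry rests only on the inductive effect of the propargylic oxygen against a benzylic CH2. The alkenylcopper may also eliminate benzyloxide to an allene.

Fallback, setting out from 4 and returning at 10 (7, 8 and 9 are bypassed): the trisubstituted alkene is built by carbonyl olefination. Alkylation of ethyl (triphenylphosphoranylidene)acetate (CCOC(=O)C=P(c1ccccc1)(c1ccccc1)c1ccccc1) with 4, followed by aqueous NaOH, gives the stabilised ylide ethyl 3-[4-(benzyloxy)-3-methoxyphenyl]-2-(triphenyl-λ5-phosphanylidene)propanoate F2. Wittig reaction of F2 with benzyloxyacetaldehyde (O=CCOCc1ccccc1) should give ethyl (2E)-4-(benzyloxy)-2-{[4-(benzyloxy)-3-methoxyphenyl]methyl}but-2-enoate F3, with the ester trans to CH2OBn. Reduction of F3 with i-Bu2AlH gives (2E)-4-(benzyloxy)-2-{[4-(benzyloxy)-3-methoxyphenyl]methyl}but-2-en-1-ol F4, and methyl chloroformate with pyridine converts F4 into (2E)-4-(benzyloxy)-2-{[4-(benzyloxy)-3-methoxyphenyl]methyl}but-2-en-1-yl methyl carbonate F5. Borylation of F5 with B2pin2 and Pd2(dba)3 (zerovalent palladium) then gives 10. The π-allyl intermediate is formed from F5 as the syn isomer, which should also be the more stable one, and boron goes to the unsubstituted terminus.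

**Step 9.** The amide may remove the hydrogen on C2 instead of one on C4, which would place the double bond between C2 and C3 and destroy the stereocentre. It may also metalate the epoxide CH2.

Fallback, setting out from 13 and returning at 15: the oxygenated carbon is first brought to the aldehyde level and the double bond is introduced afterwards. Meinwald rearrangement of 13 (catalytic BF3·OEt2, CH2Cl2, −78 °C; 1,2-hydride shift in the opened epoxide) gives (3R,4S)-6-(benzyloxy)-4-[4-(benzyloxy)-3-methoxyphenyl]-3-[(benzyloxy)methyl]-7-methoxy-1,2,3,4-tetrahydronaphthalene-2-carbaldehyde F6 as a mixture at the formyl-bearing carbon. α,β-Dehydrogenation of F6 with 2-iodoxybenzoic acid in DMSO then gives 15, with the new double bond toward benzylic C4, where it is conjugated with ring A.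

**Step 11.** The primary alkyl benzyl ether may be cleaved incompletely at temperatures that the enal and the aryl methyl ethers tolerate. The Lewis acid may also cause aromatisation of ring B or chloride addition to the enal.

Fallback, setting out from 12 and returning at 16: the protecting groups are exchanged before the enal exists. Reductive debenzylation of 12 with lithium 4,4′-di-tert-butylbiphenylide (THF, −78 °C), which spares the isolated alkene, gives (1S,2R)-7-hydroxy-1-(4-hydroxy-3-methoxyphenyl)-2-(hydroxymethyl)-6-methoxy-3-methylidene-1,2,3,4-tetrahydronaphthalene F7. Treatment of F7 with t-BuMe2SiCl and imidazole gives its tris(tert-butyldimethylsilyl) ether F8. The operations of steps 8 to 10 follow on the silylated series: dimethyldioxirane gives the silylated spiro-epoxide F9, the diethylaluminium amide gives the silylated allylic alcohol F10, and MnO2 gives the silylated enal F11. Bu4NF buffered with AcOH (THF, 0 °C) finally removes the three silyl groups from F11 and gives 16.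

## Further compounds

F1 | step 7 | (1S,2R)-1-[4-(benzyloxy)-3-methoxyphenyl]-2-[(benzyloxy)methyl]-3-{[4-(benzyloxy)-3-methoxyphenyl]methyl}but-3-en-1-ol | COc1cc([C@@H](O)[C@@H](COCc2ccccc2)C(=C)Cc2ccc(OCc3ccccc3)c(OC)c2)ccc1OCc1ccccc1
F2 | step 5 | ethyl 3-[4-(benzyloxy)-3-methoxyphenyl]-2-(triphenyl-λ5-phosphanylidene)propanoate | CCOC(=O)C(Cc1ccc(OCc2ccccc2)c(OC)c1)=P(c1ccccc1)(c1ccccc1)c1ccccc1
F3 | step 5 | ethyl (2E)-4-(benzyloxy)-2-{[4-(benzyloxy)-3-methoxyphenyl]methyl}but-2-enoate | CCOC(=O)/C(Cc1ccc(OCc2ccccc2)c(OC)c1)=C/COCc1ccccc1
F4 | step 5 | (2E)-4-(benzyloxy)-2-{[4-(benzyloxy)-3-methoxyphenyl]methyl}but-2-en-1-ol | OC/C(Cc1ccc(OCc2ccccc2)c(OC)c1)=C/COCc1ccccc1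
F5 | step 5 | (2E)-4-(benzyloxy)-2-{[4-(benzyloxy)-3-methoxyphenyl]methyl}but-2-en-1-yl methyl carbonate | COC(=O)OC/C(Cc1ccc(OCc2ccccc2)c(OC)c1)=C/COCc1ccccc1
F6 | step 9 | (3R,4S)-6-(benzyloxy)-4-[4-(benzyloxy)-3-methoxyphenyl]-3-[(benzyloxy)methyl]-7-methoxy-1,2,3,4-tetrahydronaphthalene-2-carbaldehyde (both epimers at C2 of this name) | COc1cc([C@H]2c3cc(OCc4ccccc4)c(OC)cc3CC(C=O)[C@@H]2COCc2ccccc2)ccc1OCc1ccccc1
F7 | step 11 | (1S,2R)-7-hydroxy-1-(4-hydroxy-3-methoxyphenyl)-2-(hydroxymethyl)-6-methoxy-3-methylidene-1,2,3,4-tetrahydronaphthalene | COc1cc([C@H]2c3cc(O)c(OC)cc3CC(=C)[C@@H]2CO)ccc1O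
F8 | step 11 | (1S,2R)-7-(tert-butyldimethylsilyloxy)-1-[4-(tert-butyldimethylsilyloxy)-3-methoxyphenyl]-2-[(tert-butyldimethylsilyloxy)methyl]-6-methoxy-3-methylidene-1,2,3,4-tetrahydronaphthalene | COc1cc([C@H]2c3cc(O[Si](C)(C)C(C)(C)C)c(OC)cc3CC(=C)[C@@H]2CO[Si](C)(C)C(C)(C)C)ccc1O[Si](C)(C)C(C)(C)C
F9 | step 11 | (3S,4S)-6-(tert-butyldimethylsilyloxy)-4-[4-(tert-butyldimethylsilyloxy)-3-methoxyphenyl]-3-[(tert-butyldimethylsilyloxy)methyl]-7-methoxy-3,4-dihydro-1H-spiro[naphthalene-2,2′-oxirane] (both epimers at the spiro carbon) | COc1cc([C@H]2c3cc(O[Si](C)(C)C(C)(C)C)c(OC)cc3CC3(CO3)[C@@H]2CO[Si](C)(C)C(C)(C)C)ccc1O[Si](C)(C)C(C)(C)C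
F10 | step 11 | {(3R,4S)-6-(tert-butyldimethylsilyloxy)-4-[4-(tert-butyldimethylsilyloxy)-3-methoxyphenyl]-3-[(tert-butyldimethylsilyloxy)methyl]-7-methoxy-3,4-dihydronaphthalen-2-yl}methanol | COc1cc([C@H]2c3cc(O[Si](C)(C)C(C)(C)C)c(OC)cc3C=C(CO)[C@@H]2CO[Si](C)(C)C(C)(C)C)ccc1O[Si](C)(C)C(C)(C)C
F11 | step 11 | (3R,4S)-6-(tert-butyldimethylsilyloxy)-4-[4-(tert-butyldimethylsilyloxy)-3-methoxyphenyl]-3-[(tert-butyldimethylsilyloxy)methyl]-7-methoxy-3,4-dihydronaphthalene-2-carbaldehyde | COc1cc([C@H]2c3cc(O[Si](C)(C)C(C)(C)C)c(OC)cc3C=C(C=O)[C@@H]2CO[Si](C)(C)C(C)(C)C)ccc1O[Si](C)(C)C(C)(C)C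
A1 | alternative 1 | (2E)-3-[4-(tert-butyldimethylsilyloxy)-3-methoxyphenyl]prop-2-en-1-yl 3-[4-(tert-butyldimethylsilyloxy)-3-methoxyphenyl]-2-diazo-3-oxopropanoate | COc1cc(/C=C/COC(=O)C(=[N+]=[N-])C(=O)c2ccc(O[Si](C)(C)C(C)(C)C)c(OC)c2)ccc1O[Si](C)(C)C(C)(C)C
A2 | alternative 1 | 1-[4-(tert-butyldimethylsilyloxy)-3-methoxybenzoyl]-6-[4-(tert-butyldimethylsilyloxy)-3-methoxyphenyl]-3-oxabicyclo[3.1.0]hexan-2-one (configuration as in the SMILES) | COc1cc([C@@H]2[C@H]3COC(=O)[C@@]23C(=O)c2ccc(O[Si](C)(C)C(C)(C)C)c(OC)c2)ccc1O[Si](C)(C)C(C)(C)C
A3 | alternative 2 | 3-bromo-6-{(1E)-4-[4-(tert-butyldimethylsilyloxy)-3-methoxyphenyl]-2,3-bis[(tert-butyldimethylsilyloxy)methyl]hex-1-en-5-yn-1-yl}-4-methoxy-2H-pyran-2-one (configuration as in the SMILES) | COc1cc([C@@H](C#C)[C@@H](CO[Si](C)(C)C(C)(C)C)/C(CO[Si](C)(C)C(C)(C)C)=C\c2cc(OC)c(Br)c(=O)o2)ccc1O[Si](C)(C)C(C)(C)C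
A4 | alternative 2 | 7-bromo-1-[4-(tert-butyldimethylsilyloxy)-3-methoxyphenyl]-2,3-bis[(tert-butyldimethylsilyloxy)methyl]-6-methoxy-1,2-dihydronaphthalene (configuration as in the SMILES) | COc1cc([C@H]2c3cc(Br)c(OC)cc3C=C(CO[Si](C)(C)C(C)(C)C)[C@@H]2CO[Si](C)(C)C(C)(C)C)ccc1O[Si](C)(C)C(C)(C)C
A5 | alternative 3 | 4-{1-[3-(allyloxy)-4-methoxyphenyl]-2-(acetoxymethyl)-4,4-dimethoxybutyl}-2-methoxyphenyl acetate (configuration as in the SMILES) | COC(OC)C[C@H](COC(C)=O)[C@@H](c1ccc(OC(C)=O)c(OC)c1)c1ccc(OC)c(OCC=C)c1
A6 | alternative 3 | [1-(4-acetoxy-3-methoxyphenyl)-7-(allyloxy)-3-formyl-6-methoxy-1,2-dihydronaphthalen-2-yl]methyl acetate (configuration as in the SMILES) | COc1cc([C@H]2c3cc(OCC=C)c(OC)cc3C=C(C=O)[C@@H]2COC(C)=O)ccc1OC(C)=O
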